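## Retrosynthetic overview

1. The last C–C bond, C1′–C2′ of the side chain, is made by a B‑alkyl Suzuki–Miyaura coupling of the hydroborated 5‑vinyl oxane acrylate 11 (fragment A) with the C14 dienyl iodide 29 (fragment B); desilylation and saponification follow.
2. Fragment B comes from an iterative sequence: Zr‑catalysed methylalumination/iodination, Pd‑catalysed Negishi alkyl–alkenyl coupling with a homopropargyl zinc reagent (fragment C, from but‑3‑yn‑1‑ol), then a second methylalumination/iodination. The 11′R carbinol comes from a CBS reduction.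
3. Fragment A: the oxane is closed by a new Pd‑catalysed, diastereoconvergent allylic cycloetherification of a Morita–Baylis–Hillman carbonate, which forms O–C2 and sets C2. C5 comes from a Cu‑catalysed asymmetric allylic alkylation.
4. Ring order: the molecule has one ring (the oxane); it is formed in step 7, before the fragments are joined. The target is the 2,5‑trans (diequatorial) oxane, (2R,5S).

Assumption: isopropenylmagnesium bromide (15) is bought as its THF solution; protecting‑group reagents, 9‑BBN, Me3Al and I2 are treated as reagents.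

## Route

### Fragment A (steps 1–7)

Step 1
Reactants: 1 (E)-1,4-dibromobut-2-ene
Product: 2 (E)-1-bromo-4-[(4-methoxybenzyl)oxy]but-2-ene
Conditions: 4-methoxybenzyl alcohol (1 equiv), NaH (1.05 equiv), THF, 0 °C; then 1 (3 equiv), 0 °C to rt
Reagents that add atoms: 4-methoxybenzyl alcohol, COc1ccc(CO)cc1
Why: Williamson etherification (SN2) at a primary allylic bromide; the excess of 1 suppresses the bis-ether and the E alkene is untouched.

Step 2
Reactants: 2 (E)-1-bromo-4-[(4-methoxybenzyl)oxy]but-2-ene; 3 2-(2-bromoethyl)-1,3-dioxolane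
Product: 5 2-[(3R)-3-{[(4-methoxybenzyl)oxy]methyl}pent-4-en-1-yl]-1,3-dioxolane, via Grignard reagent 4 (not isolated)
Conditions: 3, Mg, THF, 25 °C; then added to 2, CuBr·SMe2 (1 mol%), (S,S)-Taniaphos (1.2 mol%), CH2Cl2, −75 °C
Reagents that add atoms: none
Why: Cu-catalysed asymmetric allylic alkylation (anti-SN2′) of an ether-bearing (E)-allyl bromide with an alkyl Grignard reagent; the chiral Cu–bisphosphine complex selects the alkene face and the branched product, setting the future ring C5 (3R here; the ligand antipode named is assigned by analogy and is exchanged if the first run shows the opposite sense).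

Step 3
Reactants: 5 2-[(3R)-3-{[(4-methoxybenzyl)oxy]methyl}pent-4-en-1-yl]-1,3-dioxolane
Product: 6 (4R)-4-{[(4-methoxybenzyl)oxy]methyl}hex-5-enal
Conditions: 1 M aq. HCl/THF (1:3), rt
Reagents that add atoms: water, O
Why: acid-catalysed acetal hydrolysis; the PMB ether and the γ-stereocentre are inert under these conditions.

Step 4
Reactants: 6 (4R)-4-{[(4-methoxybenzyl)oxy]methyl}hex-5-enal; 7 methyl acrylate
Product: 8 methyl (6R)-3-hydroxy-6-{[(4-methoxybenzyl)oxy]methyl}-2-methylideneoct-7-enoate (about 1:1 mixture of C3 epimers)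
Conditions: 7 (3 equiv), DABCO (1,4-diazabicyclo[2.2.2]octane, 1 equiv), MeOH (2 equiv), rt, 4–6 d
Reagents that add atoms: none
Why: Morita–Baylis–Hillman reaction of an unhindered aliphatic aldehyde; the carbinol centre forms unselectively, which is harmless because step 7 erases and resets it.

Step 5
Reactants: 8 methyl (6R)-3-hydroxy-6-{[(4-methoxybenzyl)oxy]methyl}-2-methylideneoct-7-enoate
Product: 9 methyl (6R)-3-[(tert-butoxycarbonyl)oxy]-6-{[(4-methoxybenzyl)oxy]methyl}-2-methylideneoct-7-enoate (C3 epimers)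
Conditions: Boc2O (1.3 equiv), 4-(dimethylamino)pyridine (0.1 equiv), CH2Cl2, 0 °C to rt
Reagents that add atoms: di-tert-butyl dicarbonate, CC(C)(C)OC(=O)OC(=O)OC(C)(C)C
Why: nucleophile-catalysed acylation of the secondary allylic alcohol gives the tert-butyl carbonate, which later serves as leaving group and internal base source.

Step 6
Reactants: 9 methyl (6R)-3-[(tert-butoxycarbonyl)oxy]-6-{[(4-methoxybenzyl)oxy]methyl}-2-methylideneoct-7-enoate
Product: 10 methyl (6R)-3-[(tert-butoxycarbonyl)oxy]-6-(hydroxymethyl)-2-methylideneoct-7-enoate (C3 epimers)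
Conditions: DDQ (1.3 equiv), CH2Cl2/pH 7 buffer (10:1), 0 °C to rt
Reagents that add atoms: none
Why: oxidative PMB ether cleavage by DDQ; carbonate, acrylate and vinyl group are not oxidised.

Step 7
Reactants: 10 methyl (6R)-3-[(tert-butoxycarbonyl)oxy]-6-(hydroxymethyl)-2-methylideneoct-7-enoate
Product: 11 methyl 2-[(2R,5R)-5-ethenyloxan-2-yl]prop-2-enoate (2,5-trans)
Conditions: Pd2(dba)3·CHCl3 (2.5 mol%), (R,R)-DACH-phenyl Trost ligand (7.5 mol%), CH2Cl2 (0.02 M), 0 °C to rt
Reagents that add atoms: none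
Why: Proposed new method: zerovalent palladium ionises either C3 epimer of 10 (CO2 and tert-butoxide leave, the latter deprotonating the primary alcohol) to a 2-(methoxycarbonyl)allyl palladium complex whose diastereomeric forms interconvert through the η1 isomer at the unsubstituted CH2 terminus faster than they are trapped, so both epimers converge and the tethered alkoxide closes 6-exo at the substituted terminus (closure at CH2 would give an 8-membered ring) through a chair with the allyl unit and the C5 vinyl group both equatorial, the ligand pocket reinforcing this 2,5-trans (2R) outcome (the antipodal ligand is the mismatch control); the closest known chemistry is the Pd-catalysed dynamic kinetic asymmetric etherification of Morita–Baylis–Hillman carbonates with phenols and Pd-catalysed intramolecular allylic etherification to 2-vinyl oxanes, which have not been combined in a ring closure steered by a remote stereocentre.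

### Fragment B, first part (steps 8–12)

Step 8
Reactants: 12 pent-4-ynoic acid
Product: 14 N-methoxy-N-methylpent-4-ynamide, via acyl imidazole 13 (not isolated)
Conditions: CDI (1.1 equiv), CH2Cl2, rt, 1 h; then MeNH(OMe)·HCl (1.2 equiv), rt
Reagents that add atoms: N,O-dimethylhydroxylamine hydrochloride, CNOC.Cl
Why: carbonyldiimidazole activation followed by aminolysis (Weinreb amide formation) tolerates the terminal alkyne.

Step 9
Reactants: 14 N-methoxy-N-methylpent-4-ynamide; 15 isopropenylmagnesium bromide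
Product: 16 2-methylhept-1-en-6-yn-3-one
Conditions: 15 (0.5 M in THF, 2.5 equiv), THF, −20 to 0 °C; inverse quench into cold 1 M aq. HCl
Reagents that add atoms: none
Why: Grignard addition to a Weinreb amide stops at the chelated tetrahedral intermediate (extra reagent only deprotonates the alkyne), and the acidic inverse quench releases the enone without conjugate addition of the liberated amine.

Step 10
Reactants: 16 2-methylhept-1-en-6-yn-3-one
Product: 17 (3R)-2-methylhept-1-en-6-yn-3-ol
Conditions: (S)-2-methyl-CBS-oxazaborolidine [(S)-1-methyl-3,3-diphenyltetrahydro-1H,3H-pyrrolo[1,2-c][1,3,2]oxazaborole] (0.2 equiv), catecholborane (1.5 equiv), toluene, −78 °C; MeOH, then 1 M aq. NaOH wash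
Reagents that add atoms: none
Why: Corey–Bakshi–Shibata reduction in which the isopropenyl group is the large substituent, so the (S)-catalyst delivers hydride to give the 3R alcohol, while catecholborane at −78 °C does not hydroborate the alkyne or alkene.

Step 11
Reactants: 17 (3R)-2-methylhept-1-en-6-yn-3-ol
Product: 18 tert-butyl(dimethyl){[(3R)-2-methylhept-1-en-6-yn-3-yl]oxy}silane
Conditions: TBSCl (1.2 equiv), imidazole (2 equiv), DMF, rt
Reagents that add atoms: tert-butyldimethylsilyl chloride, CC(C)(C)[Si](C)(C)Cl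
Why: standard silylation of a secondary alcohol; it protects the carbinol from the organometallic steps without touching the stereocentre.

Step 12
Reactants: 18 tert-butyl(dimethyl){[(3R)-2-methylhept-1-en-6-yn-3-yl]oxy}silane
Product: 20 tert-butyl{[(3R,6E)-7-iodo-2,6-dimethylhepta-1,6-dien-3-yl]oxy}dimethylsilane, via alkenylalane 19 (not isolated)
Conditions: Me3Al (2 equiv), Cp2ZrCl2 (0.2 equiv), H2O (1 equiv), CH2Cl2, −20 °C; then I2 (1.2 equiv), THF, −20 to 0 °C
Reagents that add atoms: trimethylaluminium, C[Al](C)C; iodine, II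
Why: Zr-catalysed syn-methylalumination of the terminal alkyne (Negishi carboalumination) places Me on the internal carbon, and iodinolysis with retention gives the (E)-iodide; the 1,1-disubstituted alkene does not react.

### Fragment C (steps 13–14)

Step 13
Reactants: 21 but-3-yn-1-ol
Product: 23 4-(trimethylsilyl)but-3-yn-1-ol, via bis-silyl ether 22 (not isolated)
Conditions: n-BuLi (2.1 equiv), THF, −78 °C; TMSCl (2.2 equiv), −78 °C to rt; then 1 M aq. HCl, rt, 30 min
Reagents that add atoms: chlorotrimethylsilane, C[Si](C)(C)Cl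
Why: silylation of the O,C-dianion followed by mild acid, which cleaves only the labile O–Si bond.

Step 14
Reactants: 23 4-(trimethylsilyl)but-3-yn-1-ol
Product: 24 (4-iodobut-1-yn-1-yl)trimethylsilane
Conditions: I2 (1.2 equiv), PPh3 (1.2 equiv), imidazole (1.5 equiv), CH2Cl2, 0 °C to rt
Reagents that add atoms: iodine, II
Why: Appel-type iodination of a primary alcohol (SN2 on the alkoxyphosphonium).

### Fragment B, completion (steps 15–17)

Step 15
Reactants: 24 (4-iodobut-1-yn-1-yl)trimethylsilane; 20 tert-butyl{[(3R,6E)-7-iodo-2,6-dimethylhepta-1,6-dien-3-yl]oxy}dimethylsilane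
Product: 26 tert-butyl{[(3R,6E)-2,6-dimethyl-11-(trimethylsilyl)undeca-1,6-dien-10-yn-3-yl]oxy}dimethylsilane, via alkylzinc iodide 25 (not isolated)
Conditions: 24 (1.5 equiv), Zn dust (activated with BrCH2CH2Br/TMSCl), LiCl, THF, 40 °C; then 20 (1 equiv), PdCl2(dppf)·CH2Cl2 (3 mol%), THF, rt to 45 °C
Reagents that add atoms: none
Why: direct zinc insertion into the primary iodide followed by Negishi alkyl–alkenyl cross-coupling, which proceeds with retention of the E geometry.

Step 16
Reactants: 26 tert-butyl{[(3R,6E)-2,6-dimethyl-11-(trimethylsilyl)undeca-1,6-dien-10-yn-3-yl]oxy}dimethylsilane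
Product: 27 tert-butyl{[(3R,6E)-2,6-dimethylundeca-1,6-dien-10-yn-3-yl]oxy}dimethylsilane
Conditions: K2CO3 (0.5 equiv), MeOH/THF, rt
Reagents that add atoms: none
Why: base-catalysed methanolysis of the C(sp)–SiMe3 bond; the TBS ether is stable.

Step 17
Reactants: 27 tert-butyl{[(3R,6E)-2,6-dimethylundeca-1,6-dien-10-yn-3-yl]oxy}dimethylsilane
Product: 29 tert-butyl{[(3R,6E,10E)-11-iodo-2,6,10-trimethylundeca-1,6,10-trien-3-yl]oxy}dimethylsilane, via alkenylalane 28 (not isolated)
Conditions: Me3Al (2 equiv), Cp2ZrCl2 (0.2 equiv), H2O (1 equiv), CH2Cl2, −20 °C; then I2 (1.2 equiv), THF, −20 to 0 °C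
Reagents that add atoms: trimethylaluminium, C[Al](C)C; iodine, II
Why: second Zr-catalysed syn-methylalumination/iodinolysis, selective for the terminal alkyne over the tri- and disubstituted alkenes, sets the second E trisubstituted alkene.

### Fragment union and end game (steps 18–20)

Step 18
Reactants: 11 methyl 2-[(2R,5R)-5-ethenyloxan-2-yl]prop-2-enoate; 29 tert-butyl{[(3R,6E,10E)-11-iodo-2,6,10-trimethylundeca-1,6,10-trien-3-yl]oxy}dimethylsilane
Product: 31 methyl 2-[(2R,5S)-5-[(3E,7E,11R)-11-{[tert-butyl(dimethyl)silyl]oxy}-4,8,12-trimethyltrideca-3,7,12-trien-1-yl]oxan-2-yl]prop-2-enoate, via B-alkyl borane 30 (not isolated)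
Conditions: 11 (1.3 equiv), 9-BBN (0.5 M in THF, 1.35 equiv), 0 °C to rt, 3 h; then 29 (1 equiv), PdCl2(dppf)·CH2Cl2 (5 mol%), AsPh3 (10 mol%), Cs2CO3 (3 equiv), DMF/H2O, rt
Reagents that add atoms: none
Why: B-alkyl Suzuki–Miyaura coupling, in which 9-BBN adds anti-Markovnikov to the monosubstituted vinyl group faster than to the electron-poor α-branched acrylate and the C(sp3)–C(sp2) bond forms with retention of the E iodide geometry, joining the two halves.

Step 19
Reactants: 31 methyl 2-[(2R,5S)-5-[(3E,7E,11R)-11-{[tert-butyl(dimethyl)silyl]oxy}-4,8,12-trimethyltrideca-3,7,12-trien-1-yl]oxan-2-yl]prop-2-enoate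
Product: 32 methyl 2-[(2R,5S)-5-[(3E,7E,11R)-11-hydroxy-4,8,12-trimethyltrideca-3,7,12-trien-1-yl]oxan-2-yl]prop-2-enoate
Conditions: TBAF (1.5 equiv), AcOH (1.5 equiv), THF, 0 °C to rt
Reagents that add atoms: none
Why: fluoride desilylation, buffered with acetic acid so that the acrylate is not exposed to basic fluoride.

Step 20
Reactants: 32 methyl 2-[(2R,5S)-5-[(3E,7E,11R)-11-hydroxy-4,8,12-trimethyltrideca-3,7,12-trien-1-yl]oxan-2-yl]prop-2-enoate
Product: 33 2-[(2R,5S)-5-[(3E,7E,11R)-11-hydroxy-4,8,12-trimethyltrideca-3,7,12-trien-1-yl]oxan-2-yl]prop-2-enoic acid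
Conditions: LiOH·H2O (5 equiv), THF/MeOH/H2O (3:1:1), rt; then 1 M aq. HCl to pH 3, 0 °C
Reagents that add atoms: lithium hydroxide, [Li+].[OH-]
Why: saponification of the methyl ester; no stereocentre is epimerisable under these conditions and the brief mild acidification spares the allylic alcohol.

## Compound list

1 | (E)-1,4-dibromobut-2-ene | BrC/C=C/CBr | starting material
2 | (E)-1-bromo-4-[(4-methoxybenzyl)oxy]but-2-ene | BrC/C=C/COCc1ccc(OC)cc1 | intermediate
3 | 2-(2-bromoethyl)-1,3-dioxolane | BrCCC1OCCO1 | starting material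
4 | [2-(1,3-dioxolan-2-yl)ethyl]magnesium bromide (not isolated) | Br[Mg]CCC1OCCO1 | intermediate
5 | 2-[(3R)-3-{[(4-methoxybenzyl)oxy]methyl}pent-4-en-1-yl]-1,3-dioxolane | C=C[C@H](COCc1ccc(OC)cc1)CCC1OCCO1 | intermediate
6 | (4R)-4-{[(4-methoxybenzyl)oxy]methyl}hex-5-enal | C=C[C@H](COCc1ccc(OC)cc1)CCC=O | intermediate
7 | methyl acrylate | C=CC(=O)OC | starting material
8 | methyl (6R)-3-hydroxy-6-{[(4-methoxybenzyl)oxy]methyl}-2-methylideneoct-7-enoate (C3 epimers) | C=C[C@H](COCc1ccc(OC)cc1)CCC(O)C(=C)C(=O)OC | intermediate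
9 | methyl (6R)-3-[(tert-butoxycarbonyl)oxy]-6-{[(4-methoxybenzyl)oxy]methyl}-2-methylideneoct-7-enoate (C3 epimers) | C=C[C@H](COCc1ccc(OC)cc1)CCC(OC(=O)OC(C)(C)C)C(=C)C(=O)OC | intermediate
10 | methyl (6R)-3-[(tert-butoxycarbonyl)oxy]-6-(hydroxymethyl)-2-methylideneoct-7-enoate (C3 epimers) | C=C[C@H](CO)CCC(OC(=O)OC(C)(C)C)C(=C)C(=O)OC | intermediate
11 | methyl 2-[(2R,5R)-5-ethenyloxan-2-yl]prop-2-enoate | C=C[C@H]1CC[C@H](C(=C)C(=O)OC)OC1 | intermediate
12 | pent-4-ynoic acid | C#CCCC(=O)O | starting material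
13 | 1-(1H-imidazol-1-yl)pent-4-yn-1-one (not isolated) | C#CCCC(=O)n1ccnc1 | intermediate
14 | N-methoxy-N-methylpent-4-ynamide | C#CCCC(=O)N(C)OC | intermediate
15 | isopropenylmagnesium bromide (prop-1-en-2-ylmagnesium bromide) | CC(=C)[Mg]Br | starting material
16 | 2-methylhept-1-en-6-yn-3-one | C=C(C)C(=O)CCC#C | intermediate
17 | (3R)-2-methylhept-1-en-6-yn-3-ol | C=C(C)[C@H](O)CCC#C | intermediate
18 | tert-butyl(dimethyl){[(3R)-2-methylhept-1-en-6-yn-3-yl]oxy}silane | C=C(C)[C@H](O[Si](C)(C)C(C)(C)C)CCC#C | intermediate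
19 | {(1E,5R)-5-{[tert-butyl(dimethyl)silyl]oxy}-2,6-dimethylhepta-1,6-dien-1-yl}dimethylalane (not isolated) | C=C(C)[C@H](O[Si](C)(C)C(C)(C)C)CC/C(C)=C/[Al](C)C | intermediate
20 | tert-butyl{[(3R,6E)-7-iodo-2,6-dimethylhepta-1,6-dien-3-yl]oxy}dimethylsilane | C=C(C)[C@H](O[Si](C)(C)C(C)(C)C)CC/C(C)=C/I | intermediate
21 | but-3-yn-1-ol | C#CCCO | starting material
22 | trimethyl{[4-(trimethylsilyl)but-3-yn-1-yl]oxy}silane (not isolated) | C[Si](C)(C)C#CCCO[Si](C)(C)C | intermediate
23 | 4-(trimethylsilyl)but-3-yn-1-ol | C[Si](C)(C)C#CCCO | intermediate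
24 | (4-iodobut-1-yn-1-yl)trimethylsilane | C[Si](C)(C)C#CCCI | intermediate
25 | iodo[4-(trimethylsilyl)but-3-yn-1-yl]zinc (not isolated) | C[Si](C)(C)C#CCC[Zn]I | intermediate
26 | tert-butyl{[(3R,6E)-2,6-dimethyl-11-(trimethylsilyl)undeca-1,6-dien-10-yn-3-yl]oxy}dimethylsilane | C=C(C)[C@H](O[Si](C)(C)C(C)(C)C)CC/C(C)=C/CCC#C[Si](C)(C)C | intermediate
27 | tert-butyl{[(3R,6E)-2,6-dimethylundeca-1,6-dien-10-yn-3-yl]oxy}dimethylsilane | C=C(C)[C@H](O[Si](C)(C)C(C)(C)C)CC/C(C)=C/CCC#C | intermediate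
28 | {(1E,5E,9R)-9-{[tert-butyl(dimethyl)silyl]oxy}-2,6,10-trimethylundeca-1,5,10-trien-1-yl}dimethylalane (not isolated) | C=C(C)[C@H](O[Si](C)(C)C(C)(C)C)CC/C(C)=C/CC/C(C)=C/[Al](C)C | intermediate
29 | tert-butyl{[(3R,6E,10E)-11-iodo-2,6,10-trimethylundeca-1,6,10-trien-3-yl]oxy}dimethylsilane | C=C(C)[C@H](O[Si](C)(C)C(C)(C)C)CC/C(C)=C/CC/C(C)=C/I | intermediate
30 | methyl 2-{(2R,5S)-5-[2-(9-borabicyclo[3.3.1]nonan-9-yl)ethyl]oxan-2-yl}prop-2-enoate (not isolated) | B1(C2CCCC1CCC2)CC[C@H]3CC[C@H](C(=C)C(=O)OC)OC3 | intermediate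
31 | methyl 2-[(2R,5S)-5-[(3E,7E,11R)-11-{[tert-butyl(dimethyl)silyl]oxy}-4,8,12-trimethyltrideca-3,7,12-trien-1-yl]oxan-2-yl]prop-2-enoate | C=C(C)[C@H](O[Si](C)(C)C(C)(C)C)CC/C(C)=C/CC/C(C)=C/CC[C@H]1CC[C@H](C(=C)C(=O)OC)OC1 | intermediate
32 | methyl 2-[(2R,5S)-5-[(3E,7E,11R)-11-hydroxy-4,8,12-trimethyltrideca-3,7,12-trien-1-yl]oxan-2-yl]prop-2-enoate | C=C(C)[C@H](O)CC/C(C)=C/CC/C(C)=C/CC[C@H]1CC[C@H](C(=C)C(=O)OC)OC1 | intermediate
33 | 2-[(2R,5S)-5-[(3E,7E,11R)-11-hydroxy-4,8,12-trimethyltrideca-3,7,12-trien-1-yl]oxan-2-yl]prop-2-enoic acid | C=C(C)[C@H](O)CC/C(C)=C/CC/C(C)=C/CC[C@H]1CC[C@H](C(=C)C(=O)O)OC1 | target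

## Step count and risks

Total steps: 20.
Longest linear sequence: 11 steps (8–12, then 15–20, from pent-4-ynoic acid). The ring branch is 10 steps (1–7, 18–20) and the linker branch 8 (13–20).

Three steps most likely to fail:

**Step 7 (the proposed new cycloetherification).** Risks are low trans/cis selectivity, β-hydride loss from the allyl complex to a dienoate, or attack at the CH2 terminus. The fallback uses known chemistry, sets out from 8 and returns at 11. NBS/Me2S (CH2Cl2, 0 °C) transposes the allylic alcohol of 8 to methyl (2Z,6R)-2-(bromomethyl)-6-{[(4-methoxybenzyl)oxy]methyl}octa-2,7-dienoate F1. DDQ, as in step 6, gives methyl (2Z,6R)-2-(bromomethyl)-6-(hydroxymethyl)octa-2,7-dienoate F2. KOt-Bu (THF, −78 to 0 °C) then closes the ring by the established base-mediated intramolecular oxa-Michael addition/bromide elimination (SN2′). This runs under substrate control through the diequatorial chair and gives 11 after chromatographic removal of the minor cis isomer.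

**Step 18 (hydroboration/B-alkyl Suzuki–Miyaura coupling).** The risk is that 9-BBN reduces or adds to the acrylate. The fallback sets out from 11 and returns at 31, masking the acrylate before hydroboration. PhSH with catalytic Et3N (CH2Cl2, rt) adds to the acrylate to give methyl 2-[(2R,5R)-5-ethenyloxan-2-yl]-3-(phenylsulfanyl)propanoate F3 (epimers at the new α-carbon, irrelevant). 9-BBN then gives methyl 2-{(2R,5S)-5-[2-(9-borabicyclo[3.3.1]nonan-9-yl)ethyl]oxan-2-yl}-3-(phenylsulfanyl)propanoate F4 (not isolated). Coupling with 29 under the step 18 conditions gives methyl 2-[(2R,5S)-5-[(3E,7E,11R)-11-{[tert-butyl(dimethyl)silyl]oxy}-4,8,12-trimethyltrideca-3,7,12-trien-1-yl]oxan-2-yl]-3-(phenylsulfanyl)propanoate F5. NaIO4 (MeOH/H2O, 0 °C) oxidises only sulfur, giving methyl 2-[(2R,5S)-5-[(3E,7E,11R)-11-{[tert-butyl(dimethyl)silyl]oxy}-4,8,12-trimethyltrideca-3,7,12-trien-1-yl]oxan-2-yl]-3-(phenylsulfinyl)propanoate F6. Thermal syn-elimination (toluene, CaCO3, 110 °C) regenerates the acrylate and returns 31.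

**Step 10 (CBS reduction).** The risk is incomplete enantioselectivity at a remote centre that cannot be upgraded later, because the resulting diastereomers of 33 would be inseparable.

## Further compounds

F1 | step 7 | methyl (2Z,6R)-2-(bromomethyl)-6-{[(4-methoxybenzyl)oxy]methyl}octa-2,7-dienoate | C=C[C@H](COCc1ccc(OC)cc1)CC/C=C(CBr)/C(=O)OC
F2 | step 7 | methyl (2Z,6R)-2-(bromomethyl)-6-(hydroxymethyl)octa-2,7-dienoate | C=C[C@H](CO)CC/C=C(CBr)/C(=O)OC
F3 | step 18 | methyl 2-[(2R,5R)-5-ethenyloxan-2-yl]-3-(phenylsulfanyl)propanoate (α-epimers) | C=C[C@H]1CC[C@H](C(CSc2ccccc2)C(=O)OC)OC1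
F4 | step 18 | methyl 2-{(2R,5S)-5-[2-(9-borabicyclo[3.3.1]nonan-9-yl)ethyl]oxan-2-yl}-3-(phenylsulfanyl)propanoate (not isolated) | B1(C2CCCC1CCC2)CC[C@H]3CC[C@H](C(CSc4ccccc4)C(=O)OC)OC3
F5 | step 18 | methyl 2-[(2R,5S)-5-[(3E,7E,11R)-11-{[tert-butyl(dimethyl)silyl]oxy}-4,8,12-trimethyltrideca-3,7,12-trien-1-yl]oxan-2-yl]-3-(phenylsulfanyl)propanoate | C=C(C)[C@H](O[Si](C)(C)C(C)(C)C)CC/C(C)=C/CC/C(C)=C/CC[C@H]1CC[C@H](C(CSc2ccccc2)C(=O)OC)OC1
F6 | step 18 | methyl 2-[(2R,5S)-5-[(3E,7E,11R)-11-{[tert-butyl(dimethyl)silyl]oxy}-4,8,12-trimethyltrideca-3,7,12-trien-1-yl]oxan-2-yl]-3-(phenylsulfinyl)propanoate | C=C(C)[C@H](O[Si](C)(C)C(C)(C)C)CC/C(C)=C/CC/C(C)=C/CC[C@H]1CC[C@H](C(CS(=O)c2ccccc2)C(=O)OC)OC1
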